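**Plan**
1. Atom labels follow the pentalene core: C1(=O)–C2=C3(styryl)–C3a(H)–C4(aryl)=C5(aryl)–C6(=O)–C6a(OH). Ring A is C1/C2/C3/C3a/C6a, ring B is C3a/C4/C5/C6/C6a. All seven phenols travel as methyl ethers.
2. Cuts, last bond first: C3a–C3 (ring A, vinylogous Michael addition onto an ynone), C1–C2 (acetylide plus a C6a aldehyde that comes from a vinyl group), then C3a–C6a (ring B).
3. The feature behind the third cut: in ring B the C6 ketone sits beside the C6a tertiary alcohol. This 5-hydroxycyclopent-2-enone is therefore the acyloin isomer of a 1-acryloylcyclobut-2-en-1-ol (C6 carbinol, C6a acyl carbon), and a 1,2-shift of C3a from C6 to C6a links the two.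
4. The cyclobutenol is cut at C6–C6a (lithiated alkoxyallene as acryloyl anion equivalent plus a 2,3-diarylcyclobutenone). The cyclobutenone is cut at its ring bonds (dichloroketene plus aryl ynol ether) and at C4–aryl (aryllithium addition with carbonyl transposition).
5. Forward order: four-membered ring, then ring B by ring enlargement, then ring A by 5-endo-dig closure, then global deprotection.
6. Stereochemistry: (R)-C6 is secured with a D-glucose-derived allenyl ether and separation of diastereomers, is relayed to (S)-C6a in the chelated shift, and (S)-C3a follows from the obligatory cis fusion of the two five-membered rings.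

Key step: step 9

Remark on the chemistry: the sense of induction of the glucose auxiliary in step 7 is not predicted. The route counts only on chromatographic separation of the two carbinol diastereomers, and the assignment of the (1R) isomer would rest on crystallography.

**Route**

Step 1
Reactants: 1 5-iodo-1,2,3-trimethoxybenzene; 2 ethoxyacetylene
Product: 5 5-(ethoxyethynyl)-1,2,3-trimethoxybenzene, via lithium ethoxyacetylide 3 (not isolated), via ethoxyethynylzinc chloride 4 (not isolated)
Conditions: 2, n-BuLi, THF, −78 °C; ZnCl2, −78 → 0 °C; then 1, Pd(PPh3)4 (5 mol%), rt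
Reagents that add atoms: none
Why: Negishi coupling of an alkynylzinc chloride with an aryl iodide under zerovalent palladium catalysis is a routine sp–sp2 bond construction, and the zinc acetylide avoids the copper and amine salts that hydrate ynol ethers.

Step 2
Reactants: 5 5-(ethoxyethynyl)-1,2,3-trimethoxybenzene; 6 trichloroacetyl chloride
Product: 7 4,4-dichloro-3-ethoxy-2-(3,4,5-trimethoxyphenyl)cyclobut-2-en-1-one
Conditions: Zn–Cu couple, Et2O/DME, 0 °C → rt, slow addition of 6; crude product taken on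
Reagents that add atoms: none
Why: Ketene–alkyne [2+2] cycloaddition with dichloroketene made in the flask: the alkyne carbon β to the ethoxy oxygen is the nucleophilic one and bonds to the ketene carbonyl carbon, so the aryl group ends up next to the ketone and the ethoxy group next to CCl2, while DME ties up the ZnCl2 that would otherwise attack the ynol ether.

Step 3
Reactants: 7 4,4-dichloro-3-ethoxy-2-(3,4,5-trimethoxyphenyl)cyclobut-2-en-1-one
Product: 8 3-ethoxy-2-(3,4,5-trimethoxyphenyl)cyclobut-2-en-1-one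
Conditions: Zn dust, AcOH, TMEDA, EtOH, 0 °C → rt
Reagents that add atoms: none
Why: Zinc-mediated reductive dechlorination of the α,α-dichloroketone is the standard sequel to dichloroketene cycloadditions and spares the vinylogous ester.

Step 4
Reactants: 8 3-ethoxy-2-(3,4,5-trimethoxyphenyl)cyclobut-2-en-1-one; 9 1-bromo-3,5-dimethoxybenzene
Product: 12 3-(3,5-dimethoxyphenyl)-2-(3,4,5-trimethoxyphenyl)cyclobut-2-en-1-one, via 3,5-dimethoxyphenyllithium 10 (not isolated), via lithium cyclobutenolate adduct 11 (not isolated)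
Conditions: 9, n-BuLi, THF, −78 °C; add 8, −78 °C; 1 M aq HCl added at −78 °C, then 0 °C → rt
Reagents that add atoms: water, O
Why: Halogen–lithium exchange and 1,2-addition of the aryllithium to the 3-alkoxycyclobutenone, then acid hydrolysis of the tertiary allylic alcohol with 1,3-carbonyl transposition (Stork–Danheiser sequence), place the second aryl group on the β-carbon without any electrophilic halogenation of the electron-rich rings, and C4 is not deprotonated because its enolate would be a cyclobutadiene.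

Step 5
Reactants: 13 1,2:5,6-di-O-isopropylidene-α-D-glucofuranose; 14 propargyl bromide
Product: 15 1,2:5,6-di-O-isopropylidene-3-O-(prop-2-yn-1-yl)-α-D-glucofuranose
Conditions: NaH, Bu4NI (cat.), THF, 0 °C → rt
Reagents that add atoms: none
Why: Williamson ether synthesis on the single free hydroxyl of the diacetonide.

Step 6
Reactants: 15 1,2:5,6-di-O-isopropylidene-3-O-(prop-2-yn-1-yl)-α-D-glucofuranose
Product: 16 1,2:5,6-di-O-isopropylidene-3-O-(propa-1,2-dien-1-yl)-α-D-glucofuranose
Conditions: KOtBu (30 mol%), THF, rt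
Reagents that add atoms: none
Why: Base-catalysed prototropic isomerisation of a propargyl ether to the allenyl ether, which stops at the allene under catalytic alkoxide at room temperature.

Step 7
Reactants: 16 1,2:5,6-di-O-isopropylidene-3-O-(propa-1,2-dien-1-yl)-α-D-glucofuranose; 12 3-(3,5-dimethoxyphenyl)-2-(3,4,5-trimethoxyphenyl)cyclobut-2-en-1-one
Product: 18 (1R)-3-(3,5-dimethoxyphenyl)-1-[1-(glucofuranos-3-O-yl)propa-1,2-dien-1-yl]-2-(3,4,5-trimethoxyphenyl)cyclobut-2-en-1-ol (sugar = the diacetonide of 13), via lithiated allenyl ether 17 (not isolated)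
Conditions: 16, n-BuLi, THF, −78 °C; add 12, −78 °C; AcOH/THF quench at −78 °C; chromatography on Et3N-deactivated silica
Reagents that add atoms: none
Why: α-Lithiation of an alkoxyallene and 1,2-addition to the strained, non-enolisable cyclobutenone carbonyl is the standard acryloyl-anion-equivalent chemistry; the C6 carbinol forms under the influence of the sugar auxiliary, only modest facial bias is counted on, and the (1R) diastereomer is secured by chromatographic separation from its (1S) epimer, the cold quench preventing alkoxide-accelerated opening of the cyclobutene.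

Step 8
Reactants: 18 (1R)-allenyl carbinol carrying the glucose auxiliary
Product: 19 1-[(1R)-3-(3,5-dimethoxyphenyl)-1-hydroxy-2-(3,4,5-trimethoxyphenyl)cyclobut-2-en-1-yl]prop-2-en-1-one
Conditions: 0.5 M aq H2SO4 (cat.), THF, 0 °C, short contact; NaHCO3 work-up
Reagents that add atoms: water, O
Why: Mild acid hydrolysis of the allenyl enol ether (protonation at the central allene carbon, hydration of the oxocarbenium ion, loss of the sugar alcohol) unmasks the vinyl ketone much faster than the acetonides or the tertiary carbinol react, so the stereocenter is untouched.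

Step 9
Reactants: 19 1-[(1R)-3-(3,5-dimethoxyphenyl)-1-hydroxy-2-(3,4,5-trimethoxyphenyl)cyclobut-2-en-1-yl]prop-2-en-1-one
Product: 20 (5S)-3-(3,5-dimethoxyphenyl)-5-ethenyl-5-hydroxy-2-(3,4,5-trimethoxyphenyl)cyclopent-2-en-1-one
Conditions: Sc(OTf)3 (10–20 mol%), BHT (trace), CH2Cl2 (0.02 M), −20 °C → rt
Reagents that add atoms: none
Why: Sc(OTf)3 binds the C6 hydroxyl and the acryloyl oxygen as a five-membered chelate, which makes the C6a carbonyl carbon electrophilic and holds O–C6–C6a=O syn-periplanar, and the C6–C3a σ bond, standing above the carbonyl plane, then shifts suprafacially to C6a while C6 becomes a ketone. This is the α-ketol (acyloin) rearrangement in its ring-enlarging form, known for 1-acylcyclobutanols and for the D-homoannulation of 17-hydroxy-20-keto steroids; here the ring also carries the C4=C5 double bond. Ring B is closed by a concerted 1,2-alkyl shift that enlarges the four-membered ring to a five-membered one, driven by release of cyclobutene strain and by the conjugation gained between the new C6 ketone and C4=C5. The new C6a stereocenter is controlled by the C6 carbinol, because in the chelate the CH2 carbon can reach only one face of the carbonyl, so (R)-C6 gives (S)-C6a. The step needs migration of C3a and not of the vinylic carbon C5, which would go to the opposite face and give a non-conjugated ketone; this is secured by the better migrating ability of the sp3 C–C bond (the C5 bond is sp2-hybridised and its π orbital could only bridge through a housane-like array) and by the enone conjugation that only the C3a shift develops. Ionisation at C6 is not expected because the acyl group destabilises a cation there, and low temperature, high dilution and a radical inhibitor keep the vinyl ketone from oligomerising.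

Step 10
Reactants: 20 (5S)-3-(3,5-dimethoxyphenyl)-5-ethenyl-5-hydroxy-2-(3,4,5-trimethoxyphenyl)cyclopent-2-en-1-one
Product: 21 (5S)-3-(3,5-dimethoxyphenyl)-5-ethenyl-5-(triethylsilyloxy)-2-(3,4,5-trimethoxyphenyl)cyclopent-2-en-1-one
Conditions: TESOTf, 2,6-lutidine, CH2Cl2, −78 → 0 °C
Reagents that add atoms: triethylsilyl trifluoromethanesulfonate, CC[Si](CC)(CC)OS(=O)(=O)C(F)(F)F
Why: Silylation of a tertiary alcohol with a silyl triflate and a hindered pyridine base; the ether blocks oxa-Michael (furanone) closure onto the later ynone and retro-aldol loss of the C1 carbon.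

Step 11
Reactants: 21 (5S)-3-(3,5-dimethoxyphenyl)-5-ethenyl-5-(triethylsilyloxy)-2-(3,4,5-trimethoxyphenyl)cyclopent-2-en-1-one
Product: 23 (1S)-4-(3,5-dimethoxyphenyl)-2-oxo-1-(triethylsilyloxy)-3-(3,4,5-trimethoxyphenyl)cyclopent-3-ene-1-carbaldehyde, via vicinal diol 22 (not isolated)
Conditions: OsO4 (2 mol%), NaIO4, 2,6-lutidine, dioxane/H2O (3:1), rt
Reagents that add atoms: osmium tetroxide, O=[Os](=O)(=O)=O; sodium periodate, [Na+].[O-]I(=O)(=O)=O
Why: Lemieux–Johnson oxidation (catalytic dihydroxylation, then periodate cleavage in the same flask): OsO4 selects the monosubstituted vinyl group over the tetrasubstituted, electron-poor enone double bond and leaves the electron-rich arenes alone, which ozone might not.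

Step 12
Reactants: 24 3,5-dimethoxybenzaldehyde; 25 (triphenylphosphoranylidene)acetaldehyde
Product: 26 (2E)-3-(3,5-dimethoxyphenyl)prop-2-enal
Conditions: toluene, 80 °C
Reagents that add atoms: none
Why: Wittig olefination with a carbonyl-stabilised ylide, which gives the (E)-enal.

Step 13
Reactants: 26 (2E)-3-(3,5-dimethoxyphenyl)prop-2-enal
Product: 27 1-[(1E)-4,4-dibromobuta-1,3-dien-1-yl]-3,5-dimethoxybenzene
Conditions: CBr4, PPh3, CH2Cl2, 0 °C
Reagents that add atoms: carbon tetrabromide, BrC(Br)(Br)Br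
Why: Corey–Fuchs dibromo-olefination of the enal with the ylide made in the flask from CBr4 and PPh3.

Step 14
Reactants: 27 1-[(1E)-4,4-dibromobuta-1,3-dien-1-yl]-3,5-dimethoxybenzene; 23 (1S)-4-(3,5-dimethoxyphenyl)-2-oxo-1-(triethylsilyloxy)-3-(3,4,5-trimethoxyphenyl)cyclopent-3-ene-1-carbaldehyde
Product: 29 (5S)-3-(3,5-dimethoxyphenyl)-5-[(4E)-5-(3,5-dimethoxyphenyl)-1-hydroxypent-4-en-2-yn-1-yl]-5-(triethylsilyloxy)-2-(3,4,5-trimethoxyphenyl)cyclopent-2-en-1-one (both carbinol epimers), via lithium enynide 28 (not isolated)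
Conditions: 27, n-BuLi (2 equiv), THF, −78 °C; add 23, −78 °C; AcOH/THF quench at −78 °C
Reagents that add atoms: none
Why: The second stage of the Corey–Fuchs sequence (bromine–lithium exchange, Fritsch–Buttenberg–Wiechell shift, deprotonation) delivers the lithium acetylide, which adds at −78 °C to the aldehyde far faster than to the hindered conjugated ring ketone; the new carbinol centre forms without control and is removed in the next step, and the cold quench forestalls silyl migration and retro-aldol cleavage of the alkoxide.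

Step 15
Reactants: 29 propargylic alcohol (both epimers)
Product: 30 (5S)-3-(3,5-dimethoxyphenyl)-5-[(4E)-5-(3,5-dimethoxyphenyl)pent-4-en-2-ynoyl]-5-(triethylsilyloxy)-2-(3,4,5-trimethoxyphenyl)cyclopent-2-en-1-one
Conditions: Dess–Martin periodinane, pyridine, CH2Cl2, 0 °C → rt
Reagents that add atoms: none
Why: Dess–Martin oxidation of the secondary propargylic alcohol under buffered, non-basic conditions that leave the silyl ether and the acidic C3a–H alone.

Step 16
Reactants: 30 ynone
Product: 31 (3aS,6aS)-4-(3,5-dimethoxyphenyl)-3-[(E)-2-(3,5-dimethoxyphenyl)ethenyl]-6a-(triethylsilyloxy)-5-(3,4,5-trimethoxyphenyl)-3a,6a-dihydropentalene-1,6-dione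
Conditions: Cs2CO3 (20 mol%), MeCN, 0 °C → rt; AcOH quench once the ynone is consumed
Reagents that add atoms: none
Why: Intramolecular vinylogous Michael addition: catalytic carbonate deprotonates C3a (γ to the C6 ketone) and the dienolate terminus adds to the ynone β-carbon C3 in a Baldwin-allowed 5-endo-dig closure of the kind known for enolate–ynone carbocyclisations, after which protonation at C2 gives the ring A enone; C3a can bond only on the face of ring B on which the C6a acyl arm stands, so the cis ring fusion and hence (3aS) follow from (6aS).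

Step 17
Reactants: 31 silyl-protected heptamethyl ether
Product: 32 (3aS,6aS)-4-(3,5-dihydroxyphenyl)-3-[(E)-2-(3,5-dihydroxyphenyl)ethenyl]-6a-hydroxy-5-(3,4,5-trihydroxyphenyl)-3a,6a-dihydropentalene-1,6-dione
Conditions: BBr3 (excess), CH2Cl2, −78 °C → rt; then H2O/THF, 0 °C → rt
Reagents that add atoms: none
Why: BBr3 cleavage of aryl methyl ethers is the standard last step for polyphenols, the silyl ether falls to the same reagent and to the HBr formed on quenching, and the two stereocenters cannot be scrambled because C6a is flanked by two carbonyl groups and the ring fusion can only be cis.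

**Compound list**
1 | 5-iodo-1,2,3-trimethoxybenzene | COc1cc(I)cc(OC)c1OC | starting material
2 | ethoxyacetylene (ethoxyethyne) | CCOC#C | starting material
3 | lithium ethoxyacetylide (formed in the flask) | CCOC#C[Li] | intermediate
4 | ethoxyethynylzinc chloride (formed in the flask) | CCOC#C[Zn]Cl | intermediate
5 | 5-(ethoxyethynyl)-1,2,3-trimethoxybenzene | CCOC#Cc1cc(OC)c(OC)c(OC)c1 | intermediate
6 | trichloroacetyl chloride | ClC(=O)C(Cl)(Cl)Cl | starting material
7 | 4,4-dichloro-3-ethoxy-2-(3,4,5-trimethoxyphenyl)cyclobut-2-en-1-one | O=C1C(c2cc(OC)c(OC)c(OC)c2)=C(OCC)C1(Cl)Cl | intermediate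
8 | 3-ethoxy-2-(3,4,5-trimethoxyphenyl)cyclobut-2-en-1-one | O=C1CC(OCC)=C1c1cc(OC)c(OC)c(OC)c1 | intermediate
9 | 1-bromo-3,5-dimethoxybenzene | COc1cc(Br)cc(OC)c1 | starting material
10 | 3,5-dimethoxyphenyllithium (formed in the flask) | [Li]c1cc(OC)cc(OC)c1 | intermediate
11 | lithium 1-(3,5-dimethoxyphenyl)-3-ethoxy-2-(3,4,5-trimethoxyphenyl)cyclobut-2-en-1-olate, racemic (formed in the flask) | [Li]OC1(c2cc(OC)cc(OC)c2)CC(OCC)=C1c1cc(OC)c(OC)c(OC)c1 | intermediate
12 | 3-(3,5-dimethoxyphenyl)-2-(3,4,5-trimethoxyphenyl)cyclobut-2-en-1-one | O=C1CC(c2cc(OC)cc(OC)c2)=C1c1cc(OC)c(OC)c(OC)c1 | intermediate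
13 | 1,2:5,6-di-O-isopropylidene-α-D-glucofuranose (diacetone-D-glucose) | CC1(C)OC[C@@H](O1)[C@H]2O[C@@H]3OC(C)(C)O[C@@H]3[C@H]2O | starting material
14 | propargyl bromide (3-bromoprop-1-yne) | C#CCBr | starting material
15 | 1,2:5,6-di-O-isopropylidene-3-O-(prop-2-yn-1-yl)-α-D-glucofuranose | CC1(C)OC[C@@H](O1)[C@H]2O[C@@H]3OC(C)(C)O[C@@H]3[C@H]2OCC#C | intermediate
16 | 1,2:5,6-di-O-isopropylidene-3-O-(propa-1,2-dien-1-yl)-α-D-glucofuranose | CC1(C)OC[C@@H](O1)[C@H]2O[C@@H]3OC(C)(C)O[C@@H]3[C@H]2OC=C=C | intermediate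
17 | 16 lithiated at the oxygen-bearing allene carbon (formed in the flask) | CC1(C)OC[C@@H](O1)[C@H]2O[C@@H]3OC(C)(C)O[C@@H]3[C@H]2OC([Li])=C=C | intermediate
18 | (1R)-3-(3,5-dimethoxyphenyl)-1-[1-(1,2:5,6-di-O-isopropylidene-α-D-glucofuranos-3-O-yl)propa-1,2-dien-1-yl]-2-(3,4,5-trimethoxyphenyl)cyclobut-2-en-1-ol | CC1(C)OC[C@@H](O1)[C@H]2O[C@@H]3OC(C)(C)O[C@@H]3[C@H]2OC(=C=C)[C@@]4(O)CC(c5cc(OC)cc(OC)c5)=C4c6cc(OC)c(OC)c(OC)c6 | intermediate
19 | 1-[(1R)-3-(3,5-dimethoxyphenyl)-1-hydroxy-2-(3,4,5-trimethoxyphenyl)cyclobut-2-en-1-yl]prop-2-en-1-one | C=CC(=O)[C@@]1(O)CC(c2cc(OC)cc(OC)c2)=C1c1cc(OC)c(OC)c(OC)c1 | intermediate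
20 | (5S)-3-(3,5-dimethoxyphenyl)-5-ethenyl-5-hydroxy-2-(3,4,5-trimethoxyphenyl)cyclopent-2-en-1-one | O=C1C(c2cc(OC)c(OC)c(OC)c2)=C(c2cc(OC)cc(OC)c2)C[C@]1(O)C=C | intermediate
21 | (5S)-3-(3,5-dimethoxyphenyl)-5-ethenyl-5-(triethylsilyloxy)-2-(3,4,5-trimethoxyphenyl)cyclopent-2-en-1-one | O=C1C(c2cc(OC)c(OC)c(OC)c2)=C(c2cc(OC)cc(OC)c2)C[C@]1(O[Si](CC)(CC)CC)C=C | intermediate
22 | (5S)-5-(1,2-dihydroxyethyl)-3-(3,5-dimethoxyphenyl)-5-(triethylsilyloxy)-2-(3,4,5-trimethoxyphenyl)cyclopent-2-en-1-one, both side-chain epimers (formed in the flask) | O=C1C(c2cc(OC)c(OC)c(OC)c2)=C(c2cc(OC)cc(OC)c2)C[C@]1(O[Si](CC)(CC)CC)C(O)CO | intermediate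
23 | (1S)-4-(3,5-dimethoxyphenyl)-2-oxo-1-(triethylsilyloxy)-3-(3,4,5-trimethoxyphenyl)cyclopent-3-ene-1-carbaldehyde | O=C1C(c2cc(OC)c(OC)c(OC)c2)=C(c2cc(OC)cc(OC)c2)C[C@]1(O[Si](CC)(CC)CC)C=O | intermediate
24 | 3,5-dimethoxybenzaldehyde | COc1cc(C=O)cc(OC)c1 | starting material
25 | (triphenylphosphoranylidene)acetaldehyde | O=CC=P(c1ccccc1)(c1ccccc1)c1ccccc1 | starting material
26 | (2E)-3-(3,5-dimethoxyphenyl)prop-2-enal | O=C/C=C/c1cc(OC)cc(OC)c1 | intermediate
27 | 1-[(1E)-4,4-dibromobuta-1,3-dien-1-yl]-3,5-dimethoxybenzene | BrC(Br)=C/C=C/c1cc(OC)cc(OC)c1 | intermediate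
28 | lithium (3E)-4-(3,5-dimethoxyphenyl)but-3-en-1-yn-1-ide (formed in the flask) | [Li]C#C/C=C/c1cc(OC)cc(OC)c1 | intermediate
29 | (5S)-3-(3,5-dimethoxyphenyl)-5-[(4E)-5-(3,5-dimethoxyphenyl)-1-hydroxypent-4-en-2-yn-1-yl]-5-(triethylsilyloxy)-2-(3,4,5-trimethoxyphenyl)cyclopent-2-en-1-one, both carbinol epimers | O=C1C(c2cc(OC)c(OC)c(OC)c2)=C(c2cc(OC)cc(OC)c2)C[C@]1(O[Si](CC)(CC)CC)C(O)C#C/C=C/c1cc(OC)cc(OC)c1 | intermediate
30 | (5S)-3-(3,5-dimethoxyphenyl)-5-[(4E)-5-(3,5-dimethoxyphenyl)pent-4-en-2-ynoyl]-5-(triethylsilyloxy)-2-(3,4,5-trimethoxyphenyl)cyclopent-2-en-1-one | O=C1C(c2cc(OC)c(OC)c(OC)c2)=C(c2cc(OC)cc(OC)c2)C[C@]1(O[Si](CC)(CC)CC)C(=O)C#C/C=C/c1cc(OC)cc(OC)c1 | intermediate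
31 | (3aS,6aS)-4-(3,5-dimethoxyphenyl)-3-[(E)-2-(3,5-dimethoxyphenyl)ethenyl]-6a-(triethylsilyloxy)-5-(3,4,5-trimethoxyphenyl)-3a,6a-dihydropentalene-1,6-dione | O=C1C=C(/C=C/c2cc(OC)cc(OC)c2)[C@H]2C(c3cc(OC)cc(OC)c3)=C(c3cc(OC)c(OC)c(OC)c3)C(=O)[C@@]12O[Si](CC)(CC)CC | intermediate
32 | (3aS,6aS)-4-(3,5-dihydroxyphenyl)-3-[(E)-2-(3,5-dihydroxyphenyl)ethenyl]-6a-hydroxy-5-(3,4,5-trihydroxyphenyl)-3a,6a-dihydropentalene-1,6-dione | O=C1C=C(/C=C/c2cc(O)cc(O)c2)[C@H]2C(c3cc(O)cc(O)c3)=C(c3cc(O)c(O)c(O)c3)C(=O)[C@@]12O | target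

**Step count**
Total: 17 steps. Longest linear sequence: 13 steps (steps 1–4, 7–11 and 14–17, from 1 and 2).

**Steps most likely to fail**

Step 9. Under the Lewis acid, conjugate addition and oligomerisation at the vinyl ketone may outrun the 1,2-shift, and a loosely chelated conformer may let the vinylic carbon C5 shift or erode the transfer of configuration. The fallback sets out from 19 and masks the vinyl ketone. Thiophenol with catalytic Et3N in CH2Cl2 at 0 °C should add to the enone to give the saturated ketol (1R)-1-[3-(3,5-dimethoxyphenyl)-1-hydroxy-2-(3,4,5-trimethoxyphenyl)cyclobut-2-en-1-yl]-3-(phenylsulfanyl)propan-1-one F1. This ketone has no acceptor left, so it can be held in a stoichiometric chelate (Sc(OTf)3 or Al(OtBu)3, CH2Cl2, rt) until the ring enlargement to (5S)-3-(3,5-dimethoxyphenyl)-5-hydroxy-5-[2-(phenylsulfanyl)ethyl]-2-(3,4,5-trimethoxyphenyl)cyclopent-2-en-1-one F2 is complete. Oxidation with NaIO4 in aqueous methanol gives the sulfoxide F3, and thermal syn-elimination (toluene, CaCO3, 110 °C) restores the vinyl group, so the sequence comes back to the route at 20.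

Step 7. Facial discrimination by the sugar may be poor and the two carbinol diastereomers may co-elute, which would leave the configuration at C6 unsecured. The fallback sets out from 12 and replaces the auxiliary by a resolution. Commercial methoxyallene is lithiated (n-BuLi, THF, −78 °C) to 1-lithio-1-methoxyallene F4, which adds to 12 to give the racemic 1-(1-methoxyallenyl)cyclobutenol F5. Brief hydrolysis with dilute H2SO4 in THF gives the racemic acryloyl carbinol F6. The enantiomers are separated by preparative chromatography on a polysaccharide-based chiral stationary phase, and the (R)-enantiomer is 19, where the route is rejoined.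

Step 16. The free dienolate may react through oxygen (6-endo attack giving a pyranone), may expel silanolate from C6a, or may let the double bonds of the product migrate through its acidic C3a–H, all in competition with carbon–carbon bond formation. The fallback sets out from 30 and avoids any free enolate. Soft enolisation with TBSOTf and i-Pr2NEt in CH2Cl2 at −78 °C should give the tert-butyldimethylsilyl dienol ether F7 (silyloxy on C6, double bonds C6=C5 and C4=C3a). Its γ-carbon C3a is then closed onto the alkyne by π-acid catalysis with the cationic gold catalyst made from (Ph3P)AuCl and AgBF4 in wet CH2Cl2 at rt, the known 5-endo-dig carbocyclisation of silyl enol ethers onto alkynes. Protodeauration and loss of the silyl group give 31, where the route is rejoined.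

**Further compounds**
F1 | step 9 | (1R)-1-[3-(3,5-dimethoxyphenyl)-1-hydroxy-2-(3,4,5-trimethoxyphenyl)cyclobut-2-en-1-yl]-3-(phenylsulfanyl)propan-1-one | O=C(CCSc1ccccc1)[C@@]1(O)CC(c2cc(OC)cc(OC)c2)=C1c1cc(OC)c(OC)c(OC)c1
F2 | step 9 | (5S)-3-(3,5-dimethoxyphenyl)-5-hydroxy-5-[2-(phenylsulfanyl)ethyl]-2-(3,4,5-trimethoxyphenyl)cyclopent-2-en-1-one | O=C1C(c2cc(OC)c(OC)c(OC)c2)=C(c2cc(OC)cc(OC)c2)C[C@]1(O)CCSc1ccccc1
F3 | step 9 | (5S)-3-(3,5-dimethoxyphenyl)-5-hydroxy-5-[2-(phenylsulfinyl)ethyl]-2-(3,4,5-trimethoxyphenyl)cyclopent-2-en-1-one, both sulfur epimers | O=C1C(c2cc(OC)c(OC)c(OC)c2)=C(c2cc(OC)cc(OC)c2)C[C@]1(O)CCS(=O)c1ccccc1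
F4 | step 7 | 1-lithio-1-methoxyallene | COC([Li])=C=C
F5 | step 7 | racemic 3-(3,5-dimethoxyphenyl)-1-(1-methoxypropa-1,2-dien-1-yl)-2-(3,4,5-trimethoxyphenyl)cyclobut-2-en-1-ol | COC(=C=C)C1(O)CC(c2cc(OC)cc(OC)c2)=C1c1cc(OC)c(OC)c(OC)c1
F6 | step 7 | racemic 1-[3-(3,5-dimethoxyphenyl)-1-hydroxy-2-(3,4,5-trimethoxyphenyl)cyclobut-2-en-1-yl]prop-2-en-1-one | C=CC(=O)C1(O)CC(c2cc(OC)cc(OC)c2)=C1c1cc(OC)c(OC)c(OC)c1
F7 | step 16 | tert-butyldimethylsilyl dienol ether of 30 (2-silyloxycyclopenta-1,3-diene, configuration at C6a as in 30) | CC(C)(C)[Si](C)(C)OC1=C(c2cc(OC)c(OC)c(OC)c2)C(c2cc(OC)cc(OC)c2)=C[C@]1(O[Si](CC)(CC)CC)C(=O)C#C/C=C/c1cc(OC)cc(OC)c1
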